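**Plan**

- Retrosynthesis: the two O–CH2Ph bonds of the protected arms are cut first, then the two outer CH2–aryl bonds of the C6 and C8 diarylmethane arms, then the C6–CH2 and C8–CH2 bonds, which leads back to natural (2R,3R)-aromadendrin.
- Enabling feature: each of the C6 and C8 methylenes sits on ring A ortho to the C7 phenol oxygen (C6 also ortho to the C5 hydroxyl), so each can become the exocyclic carbon of a ring-A ortho-quinone methide and accept an aryl group from boron held on that oxygen.
- Forward order: no ring is built, since the chromanone core (rings A, B and C) is bought intact. Two aminomethyl arms are attached at C6 and C8 (step 1), both are converted into 4-benzyloxybenzyl arms (step 2), and the benzyl ethers are removed (step 3).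
- Stereochemistry: C2 (R) and C3 (R) come from the chiral pool. No step creates a stereocentre, and the conditions are chosen to avoid base-promoted epimerisation at C2 and C3.

Key step: step 2

Assumption: (2R,3R)-aromadendrin ((+)-dihydrokaempferol) is taken as a purchasable, enantiopure natural product. The order in which C6 and C8 react in steps 1 and 2 is not known; the intermediates are drawn with C6 reacting first, and either order leads to the same isolated products.

**Route**

Step 1
Reactants: 1 (2R,3R)-aromadendrin [(2R,3R)-3,5,7-trihydroxy-2-(4-hydroxyphenyl)chroman-4-one]; 2 bis(dimethylamino)methane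
Product: 4 (2R,3R)-6,8-bis[(dimethylamino)methyl]aromadendrin, via 6-mono Mannich base 3 (not isolated)
Conditions: Me2NCH2NMe2 (2.4 equiv), 1,4-dioxane, 20 → 45 °C, Ar; product collected by precipitation, no chromatography
Reagents that add atoms: bis(dimethylamino)methane, CN(C)CN(C)C
Why: Mannich aminomethylation with a preformed aminal, a reaction type well established for 5,7-dihydroxyflavonoids: the aminal, ionised by the acidic C7 phenol, aminomethylates C6 and then C8, the only unsubstituted carbons of the phloroglucinol-type ring A (the simple phenol of ring B needs far more forcing conditions), while the water-free, formaldehyde-free medium at no more than 45 °C disfavours methylene-bridged dimers and leaves C2 and C3 untouched.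

Step 2
Reactants: 4 (2R,3R)-6,8-bis[(dimethylamino)methyl]aromadendrin; 5 4-benzyloxyphenylboronic acid
Product: 9 (2R,3R)-6,8-bis(4-benzyloxybenzyl)aromadendrin, via C6 ortho-quinone methide 6 (not isolated), via 6-benzylated 8-aminomethyl intermediate 7 (not isolated), via C8 ortho-quinone methide 8 (not isolated)
Conditions: 4-BnOC6H4B(OH)2 (5 equiv), 4 Å MS, 1,4-dioxane, 90 °C, Ar; then aq. sorbitol/NaHCO3 wash
Reagents that add atoms: 4-benzyloxyphenylboronic acid, OB(O)c1ccc(OCc2ccccc2)cc1
Why: The boronic acid esterifies the C7 phenol of 4 and is held there by the neighbouring dimethylamino group; on heating the benzylic C–N bond ionises, ring A becomes the ortho-quinone methide 6 with an amine-ligated, tetracoordinate arylboronate on its C7 oxygen, and the 4-benzyloxyphenyl group moves from boron through its ipso carbon to the exocyclic CH2 in a six-membered transition state (B, O, C7, C6, CH2, ipso-C), which rearomatises ring A to 7, after which the same sequence at the C8 arm through 8 gives 9. The closest known reaction type is the Petasis-type, metal-free aryl transfer from boronic acids to ortho-quinone methides released from ortho-hydroxybenzylamines (phenolic Mannich bases) or ortho-hydroxybenzyl ethers, which gives ortho-hydroxydiarylmethanes; here it is run twice on one ring. No ring is closed and no stereocentre is formed, and C2 and C3 are spectators that are protected by the weakly acidic medium, because the boronic acid ties up the liberated amine and so suppresses enolisation at C3 and base-triggered opening of ring C at C2. The step needs site selectivity, regiochemistry in the incoming ring and chemoselectivity against other methide traps: the first is secured because only the two CH2NMe2 carbons placed in step 1 have an ortho phenol to expel the amine, the second because the new C–C bond forms at the carbon that carried boron and is therefore para to OBn, and the third because the aryl group is delivered intramolecularly from the methide oxygen while the methide is released slowly into an excess of 5, which should outrun attack by the ring-B phenol or methide dimerisation. Reversible chelation of boron by the C3-hydroxy/C4-keto and C5-hydroxy/C4-keto pairs is absorbed by the excess of 5 and undone in the polyol wash.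

Step 3
Reactants: 9 (2R,3R)-6,8-bis(4-benzyloxybenzyl)aromadendrin
Product: 10 gericudranin D [(2R,3R)-3,5,7-trihydroxy-6,8-bis(4-hydroxybenzyl)-2-(4-hydroxyphenyl)chroman-4-one]
Conditions: H2 (1 atm), 10% Pd/C, EtOAc/MeOH, rt
Reagents that add atoms: none
Why: Catalytic hydrogenolysis (O-debenzylation) of the two aryl benzyl ethers over palladium on carbon is fast at one atmosphere and room temperature, conditions under which the hydrogen-bonded C4 aryl ketone, the diarylmethane CH2 groups and the C2–O1 bond of 5-hydroxyflavanonols are normally retained, so C2 and C3 stay as they are.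

**Compound list**

1 | (2R,3R)-aromadendrin, (2R,3R)-3,5,7-trihydroxy-2-(4-hydroxyphenyl)chroman-4-one | O=C1c2c(O)cc(O)cc2O[C@H](c2ccc(O)cc2)[C@H]1O | starting material
2 | bis(dimethylamino)methane (N,N,N',N'-tetramethylmethanediamine) | CN(C)CN(C)C | starting material
3 | (2R,3R)-6-[(dimethylamino)methyl]aromadendrin (mono Mannich base, drawn as the 6-isomer) | O=C1c2c(O)c(CN(C)C)c(O)cc2O[C@H](c2ccc(O)cc2)[C@H]1O | intermediate
4 | (2R,3R)-6,8-bis[(dimethylamino)methyl]-3,5,7-trihydroxy-2-(4-hydroxyphenyl)chroman-4-one | O=C1c2c(O)c(CN(C)C)c(O)c(CN(C)C)c2O[C@H](c2ccc(O)cc2)[C@H]1O | intermediate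
5 | 4-benzyloxyphenylboronic acid | OB(O)c1ccc(OCc2ccccc2)cc1 | starting material
6 | (2R,3R)-8-[(dimethylamino)methyl]-3,5-dihydroxy-2-(4-hydroxyphenyl)-6-methylidene-2,3-dihydrochromene-4,7-dione (C6 ortho-quinone methide, drawn without the boron on O7) | O=C1C2=C(O)C(=C)C(=O)C(CN(C)C)=C2O[C@H](c2ccc(O)cc2)[C@H]1O | intermediate
7 | (2R,3R)-6-(4-benzyloxybenzyl)-8-[(dimethylamino)methyl]-3,5,7-trihydroxy-2-(4-hydroxyphenyl)chroman-4-one | O=C1c2c(O)c(Cc3ccc(OCc4ccccc4)cc3)c(O)c(CN(C)C)c2O[C@H](c2ccc(O)cc2)[C@H]1O | intermediate
8 | (2R,3R)-6-(4-benzyloxybenzyl)-3,5-dihydroxy-2-(4-hydroxyphenyl)-8-methylidene-2,3-dihydrochromene-4,7-dione (C8 ortho-quinone methide, drawn without the boron on O7) | O=C1C2=C(O[C@H](c3ccc(O)cc3)[C@H]1O)C(=C)C(=O)C(Cc1ccc(OCc3ccccc3)cc1)=C2O | intermediate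
9 | (2R,3R)-6,8-bis(4-benzyloxybenzyl)-3,5,7-trihydroxy-2-(4-hydroxyphenyl)chroman-4-one | O=C1c2c(O)c(Cc3ccc(OCc4ccccc4)cc3)c(O)c(Cc3ccc(OCc4ccccc4)cc3)c2O[C@H](c2ccc(O)cc2)[C@H]1O | intermediate
10 | gericudranin D, (2R,3R)-3,5,7-trihydroxy-6,8-bis(4-hydroxybenzyl)-2-(4-hydroxyphenyl)chroman-4-one | O=C1c2c(O)c(Cc3ccc(O)cc3)c(O)c(Cc3ccc(O)cc3)c2O[C@H](c2ccc(O)cc2)[C@H]1O | target

**Step count**

Total steps: 3. Longest linear sequence: 3 steps (1 → 4 → 9 → 10).

**Steps most likely to fail, with fallbacks**

1. Step 2 (key step).
- What may go wrong: ionisation of the C–N bonds may need more heat than the flavanonol tolerates, which would lead to C2 epimerisation through opening of ring C or to dehydrogenation to the flavonol. The methide may be consumed by self-condensation or by the ring-B phenol before aryl transfer. Boron may be held back by the hydroxy-ketone chelates, and the electron-rich boronic acid may protodeboronate.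
- Fallback: reverse the polarity of the CH2–aryl construction. Setting out from 1, an acid-catalysed Friedel–Crafts C-benzylation with 4-benzyloxybenzyl alcohol (OCc1ccc(OCc2ccccc2)cc1, 2.2 equiv; cat. TsOH, MeCN, 40 °C) should let the stabilised 4-alkoxybenzyl cation alkylate C6 and C8, the most nucleophilic carbons of ring A. This returns to the route at 9, which then goes through step 3. It makes no new compound (F0). Its weakness, and the reason it is not the first choice, is that the cation chooses its own sites, so O-alkylation, ring-B alkylation and mixed degrees of benzylation must be expected.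

2. Step 1.
- What may go wrong: incomplete second aminomethylation; amine-induced epimerisation or aerial oxidation of the phenolate; loss of amine from the product during isolation with formation of methylene-bridged oligomers.
- Fallback: bring in the two carbons at the aldehyde oxidation level. Setting out from 1, Duff formylation (hexamethylenetetramine, AcOH, 90 °C; then aq. HCl) should give (2R,3R)-6,8-diformylaromadendrin F1. Double reductive amination (Me2NH·HCl, NaBH(OAc)3, THF/AcOH, 0 °C → rt) then returns to the route at 4 under acidic conditions throughout.

3. Step 3.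
- What may go wrong: competing hydrogenolysis of the benzylic C2–O1 bond with opening of ring C, or inhibition of the catalyst by traces of amine or boron species so that debenzylation stalls.
- Fallback: change the protecting group so that no reduction is needed. Setting out from 4, the conditions of step 2 with 4-(tert-butyldimethylsilyloxy)phenylboronic acid (OB(O)c1ccc(O[Si](C)(C)C(C)(C)C)cc1) should give (2R,3R)-6,8-bis[4-(tert-butyldimethylsilyloxy)benzyl]aromadendrin F2. Desilylation with HF·pyridine (THF, 0 °C → rt) then returns to the route at 10.

**Further compounds**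

F0 | step 2 | none | none
F1 | step 1 | (2R,3R)-6,8-diformylaromadendrin, (2R,3R)-3,5,7-trihydroxy-2-(4-hydroxyphenyl)-4-oxochroman-6,8-dicarbaldehyde | O=C1c2c(O)c(C=O)c(O)c(C=O)c2O[C@H](c2ccc(O)cc2)[C@H]1O
F2 | step 3 | (2R,3R)-6,8-bis[4-(tert-butyldimethylsilyloxy)benzyl]-3,5,7-trihydroxy-2-(4-hydroxyphenyl)chroman-4-one | O=C1c2c(O)c(Cc3ccc(O[Si](C)(C)C(C)(C)C)cc3)c(O)c(Cc3ccc(O[Si](C)(C)C(C)(C)C)cc3)c2O[C@H](c2ccc(O)cc2)[C@H]1O
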